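The 21-membered ring is disconnected at an unfunctionalised CH2–CH2 bond of the C14 tether, between the fifth and sixth carbons counted from ring B (the hydroquinone ring); these two carbons lie far from both arenes and have like polarity. The bond is therefore made as a C=C by ring-closing olefin metathesis, which closes the macrocycle in one operation with loss of ethene; the alkene geometry is irrelevant because hydrogenation follows. The precursor is an acyclic diaryl ether with a hex-5-enyl chain on ring B and a dec-9-enyl chain on ring A (the resorcinol ring), assembled by Ullmann coupling of two separately alkylated arenes; the methyl ethers are cleaved last.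

Key step: step 6

Remark: the target has no stereocentre, so no stereocontrol is required; the geometry of the ring alkene made in step 6 is erased in step 7.

Step 1
Reactants: 1 3,5-dimethoxybenzyl bromide; 2 9-bromonon-1-ene
Product: 4 1-(dec-9-en-1-yl)-3,5-dimethoxybenzene, via non-8-en-1-ylmagnesium bromide 3 (not isolated)
Conditions: 2, Mg, THF, 40 °C; then 1, Li2CuCl4 (3 mol %), THF, −78 °C to rt
Reagents that add atoms: none
Why: Copper-catalysed sp3–sp3 cross-coupling of a primary alkyl Grignard reagent with a benzylic bromide (Kochi coupling) should join the two fragments cleanly at low temperature, the remote terminal alkene being inert to Grignard formation and to the cuprate.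

Step 2
Reactants: 4 1-(dec-9-en-1-yl)-3,5-dimethoxybenzene
Product: 5 3-(dec-9-en-1-yl)-5-methoxyphenol
Conditions: NaSEt (3 equiv), DMF, 140 °C; then aq. HCl
Reagents that add atoms: none
Why: Nucleophilic O-demethylation (SN2 attack of ethanethiolate at the methyl carbon) should stop at the monophenol, because the phenoxide formed deactivates the second methyl ether, and the isolated alkene is untouched.

Step 3
Reactants: 6 2,6-dibromo-4-methoxyphenol
Product: 7 1,3-dibromo-2,5-dimethoxybenzene
Conditions: MeI, K2CO3, acetone, reflux
Reagents that add atoms: iodomethane, CI
Why: Williamson O-methylation of the acidic 2,6-dibromophenoxide with a small electrophile should be fast and complete and masks the phenol before the organolithium step.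

Step 4
Reactants: 7 1,3-dibromo-2,5-dimethoxybenzene; 8 6-bromohex-1-ene
Product: 10 1-bromo-3-(hex-5-en-1-yl)-2,5-dimethoxybenzene, via (3-bromo-2,5-dimethoxyphenyl)lithium 9 (not isolated)
Conditions: t-BuLi (2.0 equiv), THF, −78 °C; then 8 (2 equiv), −78 °C to rt
Reagents that add atoms: none
Why: Bromine–lithium exchange on one of the two equivalent C–Br bonds (the second equivalent of t-BuLi destroys the t-BuBr formed, and a second exchange on the electron-rich aryllithium is disfavoured) should give an ortho-methoxy-stabilised aryllithium that is alkylated by the primary bromide in an SN2 reaction, leaving the other bromine for the ether coupling.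

Step 5
Reactants: 5 3-(dec-9-en-1-yl)-5-methoxyphenol; 10 1-bromo-3-(hex-5-en-1-yl)-2,5-dimethoxybenzene
Product: 11 1-[3-(dec-9-en-1-yl)-5-methoxyphenoxy]-3-(hex-5-en-1-yl)-2,5-dimethoxybenzene
Conditions: CuI (10 mol %), picolinic acid (20 mol %), K3PO4, DMSO, 100 °C
Reagents that add atoms: none
Why: Ligand-accelerated Ullmann diaryl ether synthesis, in which the monovalent copper phenoxide of 5 couples with the aryl bromide, should tolerate the ortho-methoxy group and leave both terminal alkenes untouched.

Step 6
Reactants: 11 1-[3-(dec-9-en-1-yl)-5-methoxyphenoxy]-3-(hex-5-en-1-yl)-2,5-dimethoxybenzene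
Product: 12 macrocyclic alkene, the tri-O-methyl ether of the target with a C=C between tether carbons 5 and 6 counted from ring B (E/Z mixture)
Conditions: second-generation Grubbs catalyst RuCl2(=CHPh)(SIMes)(PCy3) (10 mol %), 1,4-benzoquinone (20 mol %), CH2Cl2 (1 mM), 40 °C, slow addition of 11
Reagents that add atoms: none
Why: The ruthenium benzylidene initiates on one terminal alkene by [2+2] cycloaddition and cycloreversion (Chauvin mechanism), and the resulting ruthenium alkylidene engages the second terminal alkene through a ruthenacyclobutane that collapses to the ring C=C and Ru=CH2, with ethene escaping from the refluxing solution as the driving force. The closest known reaction type is macrocyclic ring-closing olefin metathesis of an α,ω-diene. One ring is closed, the 21-membered macrocycle, with the new double bond endocyclic. No stereocentre is formed, and the E/Z ratio is immaterial because step 7 saturates the alkene. The selectivity needed is ring closure over acyclic diene metathesis oligomerisation and over olefin migration (which would give ring-contracted homologues); high dilution with slow addition, two unhindered monosubstituted olefins brought within reach by the bent diaryl ether hinge (meta-substituted on both rings) and 1,4-benzoquinone as a scavenger of ruthenium hydrides should secure it. All phenols are capped as methyl ethers and both alkenes lie at least five atoms from any oxygen, so no chelate should sequester the catalyst.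

Step 7
Reactants: 12 macrocyclic alkene (E/Z mixture)
Product: 13 saturated macrocycle, the tri-O-methyl ether of the target
Conditions: H2 (1 atm), 10% Pd/C, EtOAc, rt
Reagents that add atoms: none
Why: Heterogeneous catalytic hydrogenation should saturate the disubstituted ring alkene, both geometric isomers converging on one product, without touching the aryl methyl ethers or the diaryl ether.

Step 8
Reactants: 13 saturated macrocycle, the tri-O-methyl ether of the target
Product: 14 target CNP0393720.0, the macrocyclic diaryl ether triol
Conditions: BBr3 (6 equiv), CH2Cl2, −78 °C to rt; then H2O, work-up under N2 (aq. Na2S2O4 wash)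
Reagents that add atoms: none
Why: Lewis acid-mediated aryl methyl ether cleavage (borate formation, then SN2 attack of bromide at methyl) should free all three phenols while the diaryl ether, which has no sp3 carbon on oxygen, survives, and the reducing work-up guards the hydroquinone ring against air oxidation.

Compound list
1 | 3,5-dimethoxybenzyl bromide | COc1cc(CBr)cc(OC)c1 | starting material
2 | 9-bromonon-1-ene | C=CCCCCCCCBr | starting material
3 | non-8-en-1-ylmagnesium bromide | C=CCCCCCCC[Mg]Br | intermediate (not isolated)
4 | 1-(dec-9-en-1-yl)-3,5-dimethoxybenzene | COc1cc(OC)cc(CCCCCCCCC=C)c1 | intermediate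
5 | 3-(dec-9-en-1-yl)-5-methoxyphenol | COc1cc(O)cc(CCCCCCCCC=C)c1 | intermediate
6 | 2,6-dibromo-4-methoxyphenol | COc1cc(Br)c(O)c(Br)c1 | starting material
7 | 1,3-dibromo-2,5-dimethoxybenzene | COc1cc(Br)c(OC)c(Br)c1 | intermediate
8 | 6-bromohex-1-ene | C=CCCCCBr | starting material
9 | (3-bromo-2,5-dimethoxyphenyl)lithium | [Li]c1cc(OC)cc(Br)c1OC | intermediate (not isolated)
10 | 1-bromo-3-(hex-5-en-1-yl)-2,5-dimethoxybenzene | COc1cc(Br)c(OC)c(CCCCC=C)c1 | intermediate
11 | 1-[3-(dec-9-en-1-yl)-5-methoxyphenoxy]-3-(hex-5-en-1-yl)-2,5-dimethoxybenzene | COc1cc(Oc2cc(OC)cc(CCCCC=C)c2OC)cc(CCCCCCCCC=C)c1 | intermediate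
12 | macrocyclic alkene, tri-O-methyl ether of the target with a C=C between tether carbons 5 and 6 counted from ring B (E/Z mixture) | COc1cc2cc(c1)Oc1cc(OC)cc(c1OC)CCCCC=CCCCCCCCC2 | intermediate
13 | saturated macrocycle, tri-O-methyl ether of the target | COc1cc2cc(c1)Oc1cc(OC)cc(c1OC)CCCCCCCCCCCCCC2 | intermediate
14 | target CNP0393720.0, macrocyclic diaryl ether triol | Oc1cc2cc(c1)Oc1cc(O)cc(c1O)CCCCCCCCCCCCCC2 | target

Total step count: 8. Longest linear sequence: 6 steps (steps 1, 2, 5, 6, 7, 8; the ring B branch, steps 3 and 4, joins at step 5 and is equally long).

Steps most likely to fail: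

Step 6. Intermolecular metathesis may outrun ring closure and give oligomers, and double-bond migration before closure may give ring-contracted homologues. Fallback: setting out from 11, Lemieux–Johnson cleavage of both terminal alkenes (OsO4 cat., NaIO4, 2,6-lutidine, dioxane/H2O) should give 9-[3-[2,5-dimethoxy-3-(5-oxopentyl)phenoxy]-5-methoxyphenyl]nonanal F1. Intramolecular McMurry coupling of F1 (TiCl3, Zn–Cu couple, DME, reflux, syringe-pump addition) should then join the two carbonyl carbons, which are the same two tether carbons, reductively, and the route is rejoined at 12.

Step 5. Oxidative addition of copper to the electron-rich, ortho-substituted bromide may be slow, so the coupling may stall and protodebromination may take over. Fallback: setting out from 10, bromine–lithium exchange (n-BuLi, THF, −78 °C), B(OMe)3 and acidic work-up should give [3-(hex-5-en-1-yl)-2,5-dimethoxyphenyl]boronic acid F2. Chan–Lam coupling of F2 with 5 (Cu(OAc)2, pyridine, 4 Å sieves, air, CH2Cl2, rt) makes the same C–O bond oxidatively at room temperature with ring B as the boron partner, and the route is rejoined at 11.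

Step 4. Lithium–bromine scrambling between aryllithium 9 and product 10 during the slow alkylation may give dialkylated arene and returned 7. Fallback: setting out from 8, zinc insertion (Zn dust, LiCl, THF) should give hex-5-en-1-ylzinc bromide F3. Negishi coupling of F3 with an excess of 7 (Pd(OAc)2, SPhos, THF, 50 °C) inverts the polarity of the two partners and avoids any aryllithium; unreacted 7 is recovered and the route is rejoined at 10.

Further compounds
F1 | step 6 | 9-[3-[2,5-dimethoxy-3-(5-oxopentyl)phenoxy]-5-methoxyphenyl]nonanal | COc1cc(Oc2cc(OC)cc(CCCCC=O)c2OC)cc(CCCCCCCCC=O)c1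
F2 | step 5 | [3-(hex-5-en-1-yl)-2,5-dimethoxyphenyl]boronic acid | COc1cc(B(O)O)c(OC)c(CCCCC=C)c1
F3 | step 4 | hex-5-en-1-ylzinc bromide | C=CCCCC[Zn]Br
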